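## Structural features

The target is a chalcone. Ring B (4-hydroxyphenyl) is joined through an (E)-enone to C8 of ring A, a benzene ring fused at C4a–C8a to ring C, a 3,4-dihydro-2H-pyran (chroman numbering: O1, C2, C3, C4, C4a, C5–C8, C8a). Ring A carries four contiguous substituents, C5–OMe, C4a–CH2(C4), C8a–O1 and C8–acyl, and two adjacent free positions, C6–H and C7–H. It is a resorcinol whose oxygen ortho to the ketone is tied into ring C while the para oxygen is methylated. Ring C holds the only stereocenter, C3 (R, secondary alcohol), between the quaternary, oxygen-bearing C2 (gem-dimethyl) and the benzylic C4. Fragile groups are the enone (Michael acceptor, E/Z-photolabile), the free phenol, and the β-hydroxy tertiary ether of ring C, which is isomeric with a five-membered 2-(2-hydroxypropan-2-yl)dihydrobenzofuran. The real difficulty is placement: a carbon substituent between two resorcinol oxygens, differentiation of those oxygens, and an O1–C2 bond to a tertiary carbon closed in the six-membered and not the five-membered mode, with C3 of defined absolute configuration. The key step exploits that C8a–C4a–C5–C6 is a 1,3-dioxygenated four-carbon chain (C8a at carboxyl level bearing O1, C5 at ketone level bearing OMe), i.e. the dienol ether of an α-acetyl δ-lactone that already contains ring C, and that C6/C7 are the only unsubstituted ring carbons, so that C7–C8 can come from a terminal ynone.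

## Logic of the disconnections

14 ⇒ 13. Only the two O–Si bonds are cut. The phenol would protonate the silyl ketene acetal of the key step, and the C3 hydroxyl must stay masked from the lactone stage onward, since a free hydroxyl there would translactonize to the five-membered isomer. Nothing is gained in skeleton. The forward step must cleave both silyl ethers without touching the enone or the aryl ethers.

13 ⇒ 7 + 11 (through 12). The bonds C6–C7 and C8–C8a of ring A are cut: the benzene ring is taken apart into the four-carbon unit C8a–C4a–C5–C6 of 7 (which carries ring C, O1, the methoxy group and C3) and the two-carbon unit C7–C8 of 11 (which carries the whole cinnamoyl arm and ring B). In one sentence, ring A is made last by cycloaddition and eliminative aromatization of 7 with 11. The cut is made here because the polarity of a 1,1,3-trioxygenated diene and a terminal ynone dictates all four contiguous substituents at once, and because O1–C8a then already exists before the arene does. The gain is that the complete skeleton falls into two non-aromatic (in ring A) fragments of similar size. The forward step demands bonding of C6 to the unsubstituted alkyne carbon, reaction at the alkyne and not the styryl alkene, and departure of the silyloxy group, not O1, from C8a on aromatization.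

7 ⇒ 6 ⇒ 5 ⇒ 4. Cut in turn are the O–Si bond together with the C6–H bond (vinylogous enolization), the O–CH3 bond at C5, and the C4a–C5 bond (acetyl to the lactone α-carbon). This reveals the diene as an α-acetyl δ-lactone in disguise and reduces it to a plain lactone. The forward steps demand C- over O-acylation of a lactone enolate, O- over C-methylation of the β-dicarbonyl, and deprotonation at the methyl group only.

4 ⇒ 3 ⇒ 2 ⇒ 1. The O1–C2 bond of ring C is traced back to a C–C bond of a cyclopentanone (oxygen insertion), then the O–Si bond and the C3–H bond are cut. Oxygen insertion forms the O–C(quaternary) bond by migration, so no oxygen nucleophile ever has to choose between five- and six-membered closure, the problem common to phenol/epoxide and hydroxy acid/lactone routes. The precursor 1 is achiral and symmetric, so C3 is set by face-selective reduction of one carbonyl. The forward steps demand migration of the quaternary carbon and a clean, enantioselective mono-reduction.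

11 ⇒ 10 ⇒ 8 + 9. The carbonyl–alkyne bond and the Cα=Cβ bond of the arm are cut. This gives two commercial pieces and an acyl donor that stops at the ketone. The forward steps demand E-selective olefination and 1,2-addition without over-addition or conjugate addition.

## Other disconnections considered

Alternative 1: (the first that comes to mind) Cut the enone Cα=Cβ bond and the O1–C2 bond, both on a preformed resorcinol ketone. Forward: C-prenylation of the commercial 2-hydroxy-4-methoxyaryl methyl ketone to 1-[2-hydroxy-4-methoxy-3-(3-methylbut-2-en-1-yl)phenyl]ethan-1-one A1; enantioselective epoxidation to 1-(3-{[(2R)-3,3-dimethyloxiran-2-yl]methyl}-2-hydroxy-4-methoxyphenyl)ethan-1-one A2; acid-mediated 6-endo opening by the phenol (the key step) to 1-[(3R)-3-hydroxy-5-methoxy-2,2-dimethyl-3,4-dihydro-2H-chromen-8-yl]ethan-1-one A3; Claisen–Schmidt condensation with a protected 4-hydroxybenzaldehyde. Grounds for preferring the chosen plan: alkylation at the carbon between the two oxygens competes with O-alkylation and with the other free ortho position. In the key step a hydrogen-bonded, weakly nucleophilic phenol must choose between the tertiary carbon (six-membered, wanted) and the secondary carbon (five-membered dihydrobenzofuran), a balance set by conditions and not by structure. The chosen plan fixes the substituent pattern by cycloaddition polarity and the O1–C2 bond by migration.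

Alternative 2: Danheiser benzannulation. Cut ring A at C8a–C4a, C5–C6 and C8–C8a into a methoxyalkyne (C4a, C5) and a vinylketene (C8a, C8, C7, C6). Forward: the thermal cascade ([2+2] cycloaddition, 4π opening, 6π closure, tautomerization) of (3R)-3-{[tert-butyl(dimethyl)silyl]oxy}-6-methoxy-2-methylhex-5-yn-2-ol A4 with a vinylketene generated from a cyclobutenone would give 2-[(2R)-2-{[tert-butyl(dimethyl)silyl]oxy}-3-hydroxy-3-methylbutyl]-3-methoxyphenol A5. Grounds: the oxygen pattern maps correctly, but the vinylketene would need an acyl group on its terminal carbon, for which no convenient precursor exists. C8 would therefore stay unsubstituted and the ketone would have to be added later by aromatic substitution. A5 also has ring C open, so the O1–C2 bond would still have to be made from a phenol and a tertiary carbinol, which brings back the five- versus six-membered closure. The key step would settle less and the route would be longer.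

Alternative 3: Ring A carried as a saturated ring and aromatized late. Cut C4–C4a and O1–C8a. Forward: Knoevenagel condensation/oxa-6π electrocyclization of the parent six-membered cyclic 1,3-diketone with the C5 enal to 2,2-dimethyl-2,6,7,8-tetrahydro-5H-chromen-5-one A6; enantioselective hydration of C3=C4 and acylation to (3R)-8-acetyl-3-hydroxy-2,2-dimethyl-2,3,4,6,7,8-hexahydro-5H-chromen-5-one A7; late dehydrogenation (the key step), O-methylation and condensation. Grounds: enolate acylation of a vinylogous ester such as A6 is expected at C6 (α to the carbonyl), whereas the target needs the acyl group at C8 (γ, next to the enol ether carbon). The natural regiochemistry thus leads to the constitutional isomer with the ketone para to O1. Regio- and enantioselective hydration of an alkene inside a cross-conjugated dienone and a late dehydrogenation next to a β-hydroxy ether add further steps and risk.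

Key step: step 9

Remark on the chemistry (assumption): the C3 descriptor read from the SMILES is R. The sense of the oxazaborolidine reduction in step 1 is assigned from the standard model with the quaternary C2 flank as the large group.

## Steps

Step 1
Reactants: 1 2,2-dimethylcyclopentane-1,3-dione
Product: 2 (3R)-3-hydroxy-2,2-dimethylcyclopentan-1-one
Conditions: (S)-Me-CBS [(3aS)-1-methyl-3,3-diphenyltetrahydro-1H,3H-pyrrolo[1,2-c][1,3,2]oxazaborole] (0.2 equiv), catecholborane (1.1 equiv), PhMe, −60 °C; MeOH, aq. NaHCO3
Reagents that add atoms: none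
Why: Corey–Bakshi–Shibata reduction; the two carbonyls of the symmetric diketone are equivalent and each has enantiotopic faces, the catalyst binds the ketone with the quaternary C2 flank as the large group and delivers hydride to one face, which by the standard model (S catalyst, large group of higher CIP rank) should give the 3R alcohol; a one-hydride borane at low temperature limits reduction of the second carbonyl.

Step 2
Reactants: 2 (3R)-3-hydroxy-2,2-dimethylcyclopentan-1-one
Product: 3 (3R)-3-{[tert-butyl(dimethyl)silyl]oxy}-2,2-dimethylcyclopentan-1-one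
Conditions: TBSCl, imidazole, DMF, 23 → 40 °C
Reagents that add atoms: tert-butyldimethylsilyl chloride, CC(C)(C)[Si](C)(C)Cl
Why: Standard silylation of a secondary alcohol; the ether blocks retro-aldol opening now and translactonization to the five-membered lactone later; the stereocenter is not touched.

Step 3
Reactants: 3 (3R)-3-{[tert-butyl(dimethyl)silyl]oxy}-2,2-dimethylcyclopentan-1-one
Product: 4 (5R)-5-{[tert-butyl(dimethyl)silyl]oxy}-6,6-dimethyloxan-2-one
Conditions: mCPBA, NaHCO3 (solid buffer), CH2Cl2, 0 → 23 °C
Reagents that add atoms: 3-chloroperbenzoic acid (mCPBA), OOC(=O)c1cccc(Cl)c1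
Why: Baeyer–Villiger oxidation; in the Criegee intermediate the quaternary carbon migrates in preference to the methylene, with retention, so oxygen is inserted between C1 and C2 and the O–C(CH3)2 bond of the future ring C is made with no five-membered alternative; the carbinol center is not involved.

Step 4
Reactants: 4 (5R)-5-{[tert-butyl(dimethyl)silyl]oxy}-6,6-dimethyloxan-2-one
Product: 5 (5R)-3-acetyl-5-{[tert-butyl(dimethyl)silyl]oxy}-6,6-dimethyloxan-2-one (mixture of C3 epimers and enol tautomer)
Conditions: LiN(SiMe3)2 (2.2 equiv), THF, −78 °C; 1-acetylimidazole (1.2 equiv), −78 → −20 °C; aq. NH4Cl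
Reagents that add atoms: 1-acetylimidazole, CC(=O)n1ccnc1
Why: Claisen-type C-acylation of a lithium lactone enolate with an acylimidazole; the second equivalent of base deprotonates the β-keto lactone as it forms; the new C3 center is irrelevant because it becomes sp2 in step 5.

Step 5
Reactants: 5 (5R)-3-acetyl-5-{[tert-butyl(dimethyl)silyl]oxy}-6,6-dimethyloxan-2-one
Product: 6 (5R)-5-{[tert-butyl(dimethyl)silyl]oxy}-3-(1-methoxyethylidene)-6,6-dimethyloxan-2-one (E/Z mixture)
Conditions: Cs2CO3, Me2SO4, DMF, 0 → 23 °C
Reagents that add atoms: dimethyl sulfate, COS(=O)(=O)OC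
Why: O-alkylation of a β-dicarbonyl enolate; a loosely paired cesium enolate in a dipolar aprotic solvent with a hard methylating agent should react at oxygen, and C-methylation would have to build a quaternary center at the substituted α-carbon; both double-bond isomers converge on the same diene in step 6.

Step 6
Reactants: 6 (5R)-5-{[tert-butyl(dimethyl)silyl]oxy}-3-(1-methoxyethylidene)-6,6-dimethyloxan-2-one
Product: 7 tert-butyl{[(3R)-5-(1-methoxyethenyl)-2,2-dimethyl-6-[(trimethylsilyl)oxy]-3,4-dihydro-2H-pyran-3-yl]oxy}dimethylsilane
Conditions: LiN(i-Pr)2, THF, −78 °C; TMSCl, −78 → 0 °C; pentane, filtration, concentration (used crude, moisture excluded)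
Reagents that add atoms: chlorotrimethylsilane, C[Si](C)(C)Cl
Why: Vinylogous (γ) deprotonation of a β-alkoxy enoate and O-silylation of the dienolate, the standard preparation of 1,1,3-trioxygenated vinylketene acetal dienes; the methyl group is the only position whose anion is conjugated with the lactone carbonyl.

Step 7
Reactants: 8 4-{[tert-butyl(dimethyl)silyl]oxy}benzaldehyde; 9 diethyl {2-[methoxy(methyl)amino]-2-oxoethyl}phosphonate
Product: 10 (2E)-3-(4-{[tert-butyl(dimethyl)silyl]oxy}phenyl)-N-methoxy-N-methylprop-2-enamide
Conditions: NaH, THF, 0 → 23 °C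
Reagents that add atoms: none
Why: Horner–Wadsworth–Emmons olefination; the stabilized phosphonate carbanion should give the E-alkene.

Step 8
Reactants: 10 (2E)-3-(4-{[tert-butyl(dimethyl)silyl]oxy}phenyl)-N-methoxy-N-methylprop-2-enamide
Product: 11 (1E)-1-(4-{[tert-butyl(dimethyl)silyl]oxy}phenyl)pent-1-en-4-yn-3-one
Conditions: HC≡CMgBr (0.5 M in THF, 1.5 equiv), THF, −20 → 0 °C; inverse quench into cold 1 M HCl
Reagents that add atoms: ethynylmagnesium bromide, C#C[Mg]Br
Why: Weinreb ketone synthesis; the magnesium-chelated tetrahedral intermediate prevents over-addition, and the acidic inverse quench protonates the liberated N,O-dimethylhydroxylamine before it can add to the ynone.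

Step 9
Reactants: 7 tert-butyl{[(3R)-5-(1-methoxyethenyl)-2,2-dimethyl-6-[(trimethylsilyl)oxy]-3,4-dihydro-2H-pyran-3-yl]oxy}dimethylsilane; 11 (1E)-1-(4-{[tert-butyl(dimethyl)silyl]oxy}phenyl)pent-1-en-4-yn-3-one
Product: 13 (2E)-1-[(3R)-3-{[tert-butyl(dimethyl)silyl]oxy}-5-methoxy-2,2-dimethyl-3,4-dihydro-2H-chromen-8-yl]-3-(4-{[tert-butyl(dimethyl)silyl]oxy}phenyl)prop-2-en-1-one, via ketal cycloadduct 12 (not isolated)
Conditions: 7 (1.5 equiv), 11 (1.0 equiv), PhMe, 4 Å MS, 2,6-lutidine (0.2 equiv), 23 → 60 °C; Et3N-deactivated SiO2
Reagents that add atoms: none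
Why: Proposed new method: diene 7 is the endocyclic analogue of a 1,1,3-trioxygenated vinylketene acetal, and its C6 terminus (raised by both oxygen donors) should add to the unsubstituted alkyne carbon of 11 while C8a closes on the acyl-bearing carbon in a strongly asynchronous thermal [4+2] cycloaddition that forms C6–C7 and C8–C8a and gives ketal 12. The closest known reaction type is the cycloaddition of mixed alkyl silyl vinylketene acetals with acetylenic ketones or esters followed by eliminative aromatization to alkoxyarenes; new here are the lactone-derived endocyclic ketene acetal and the requirement that the exocyclic silyloxy group, and not the ring oxygen, leaves. Ring A is closed by this intermolecular [4π+2π] process, and ring C is carried in intact and closes nothing. Heterolysis of C8a–OSiMe3 in 12 gives a cation that is the arenium ion of the product, stabilized by O1 and by the C5 methoxy group, and loss of the C6 proton completes the arene with release of trimethylsilanol. Silanol loss is favoured over ring opening because silanolate is the better nucleofuge by several pKa units, the exocyclic C–OSi bond lies closer to perpendicular to the cyclohexadiene π system than the C8a–O1 bond held by the fused ring, ionization of C8a–O1 can revert by return of the tethered alkoxide, and the dry, base-buffered medium with excess 7 as silanol scavenger suppresses Si–O cleavage, which would open ring C through the hemiketal. The regiochemistry (acyl at C8, ortho to O1 and para to OMe) follows from union of the nucleophilic C6 with the β-carbon of the ynone. The terminal ynone is far more electrophilic than the alkene bearing the donor-substituted aryl group, which secures chemoselectivity. The C8a stereocenter of 12 is transient and is erased, C3 is untouched, and no new stereocenter remains.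

Step 10
Reactants: 13 (2E)-1-[(3R)-3-{[tert-butyl(dimethyl)silyl]oxy}-5-methoxy-2,2-dimethyl-3,4-dihydro-2H-chromen-8-yl]-3-(4-{[tert-butyl(dimethyl)silyl]oxy}phenyl)prop-2-en-1-one
Product: 14 (2E)-1-[(3R)-3-hydroxy-5-methoxy-2,2-dimethyl-3,4-dihydro-2H-chromen-8-yl]-3-(4-hydroxyphenyl)prop-2-en-1-one
Conditions: HF·pyridine, pyridine, THF, 0 → 23 °C
Reagents that add atoms: none
Why: Fluoride-driven cleavage of the aryl and the hindered secondary silyl ether in one operation; the buffered acidic fluoride source leaves the enone, the aryl methyl ether and the tertiary aryl ether alone, and no stereocenter is involved.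

## Compound list

1 | 2,2-dimethylcyclopentane-1,3-dione | CC1(C)C(=O)CCC1=O | starting material
2 | (3R)-3-hydroxy-2,2-dimethylcyclopentan-1-one | O=C1CC[C@@H](O)C1(C)C | intermediate
3 | (3R)-3-{[tert-butyl(dimethyl)silyl]oxy}-2,2-dimethylcyclopentan-1-one | O=C1CC[C@@H](O[Si](C)(C)C(C)(C)C)C1(C)C | intermediate
4 | (5R)-5-{[tert-butyl(dimethyl)silyl]oxy}-6,6-dimethyloxan-2-one | O=C1CC[C@@H](O[Si](C)(C)C(C)(C)C)C(C)(C)O1 | intermediate
5 | (5R)-3-acetyl-5-{[tert-butyl(dimethyl)silyl]oxy}-6,6-dimethyloxan-2-one (C3 epimers, enol tautomer) | CC(=O)C1C[C@@H](O[Si](C)(C)C(C)(C)C)C(C)(C)OC1=O | intermediate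
6 | (5R)-5-{[tert-butyl(dimethyl)silyl]oxy}-3-(1-methoxyethylidene)-6,6-dimethyloxan-2-one (E/Z mixture) | COC(C)=C1C[C@@H](O[Si](C)(C)C(C)(C)C)C(C)(C)OC1=O | intermediate
7 | tert-butyl{[(3R)-5-(1-methoxyethenyl)-2,2-dimethyl-6-[(trimethylsilyl)oxy]-3,4-dihydro-2H-pyran-3-yl]oxy}dimethylsilane | C=C(OC)C1=C(O[Si](C)(C)C)OC(C)(C)[C@H](O[Si](C)(C)C(C)(C)C)C1 | intermediate
8 | 4-{[tert-butyl(dimethyl)silyl]oxy}benzaldehyde | O=Cc1ccc(O[Si](C)(C)C(C)(C)C)cc1 | starting material
9 | diethyl {2-[methoxy(methyl)amino]-2-oxoethyl}phosphonate | CCOP(=O)(CC(=O)N(C)OC)OCC | starting material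
10 | (2E)-3-(4-{[tert-butyl(dimethyl)silyl]oxy}phenyl)-N-methoxy-N-methylprop-2-enamide | CON(C)C(=O)/C=C/c1ccc(O[Si](C)(C)C(C)(C)C)cc1 | intermediate
11 | (1E)-1-(4-{[tert-butyl(dimethyl)silyl]oxy}phenyl)pent-1-en-4-yn-3-one | C#CC(=O)/C=C/c1ccc(O[Si](C)(C)C(C)(C)C)cc1 | intermediate
12 | (2E)-1-[(3R)-3-{[tert-butyl(dimethyl)silyl]oxy}-5-methoxy-2,2-dimethyl-8a-[(trimethylsilyl)oxy]-3,4,6,8a-tetrahydro-2H-chromen-8-yl]-3-(4-{[tert-butyl(dimethyl)silyl]oxy}phenyl)prop-2-en-1-one (C8a epimers) | COC1=C2C[C@@H](O[Si](C)(C)C(C)(C)C)C(C)(C)OC2(O[Si](C)(C)C)C(C(=O)/C=C/c2ccc(O[Si](C)(C)C(C)(C)C)cc2)=CC1 | intermediate (not isolated)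
13 | (2E)-1-[(3R)-3-{[tert-butyl(dimethyl)silyl]oxy}-5-methoxy-2,2-dimethyl-3,4-dihydro-2H-chromen-8-yl]-3-(4-{[tert-butyl(dimethyl)silyl]oxy}phenyl)prop-2-en-1-one | COc1ccc(C(=O)/C=C/c2ccc(O[Si](C)(C)C(C)(C)C)cc2)c2c1C[C@@H](O[Si](C)(C)C(C)(C)C)C(C)(C)O2 | intermediate
14 | (2E)-1-[(3R)-3-hydroxy-5-methoxy-2,2-dimethyl-3,4-dihydro-2H-chromen-8-yl]-3-(4-hydroxyphenyl)prop-2-en-1-one | COc1ccc(C(=O)/C=C/c2ccc(O)cc2)c2c1C[C@@H](O)C(C)(C)O2 | target

## Step count and least certain steps

Total: 10 steps. Longest linear sequence: 8 steps (steps 1–6, 9, 10); steps 7 and 8 form the second branch.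

**Step 9 (key step, Proposed new method).** The most likely failure is aromatization with expulsion of the ring oxygen instead of the silyloxy group, which opens ring C. This would occur if Si–O cleavage by adventitious protic species outruns C–O heterolysis. A second risk is a stepwise conjugate addition that ends by silyl transfer to the allenolate, leaving an open-chain adduct. The cycloaddition may also be slow because the silyloxy group sits on the inner side of the s-cis diene. The fallback uses known chemistry; it sets out from 8 and comes back at 14. Commercial 1-(2-hydroxy-4-methoxyphenyl)ethan-1-one F1 is O-alkylated at the chelated hydroxyl with 3-chloro-3-methylbut-1-yne (K2CO3, KI, CuCl2 cat., acetone) to 1-{4-methoxy-2-[(2-methylbut-3-yn-2-yl)oxy]phenyl}ethan-1-one F2. Heating (N,N-diethylaniline, 190 °C) should bring about aryl propargyl ether Claisen rearrangement to the only free ortho position and electrocyclization to 1-(5-methoxy-2,2-dimethyl-2H-chromen-8-yl)ethan-1-one F3. Jacobsen–Katsuki epoxidation ((R,R)-N,N′-bis(3,5-di-tert-butylsalicylidene)-1,2-cyclohexanediaminomanganese chloride, NaOCl, 4-phenylpyridine N-oxide) should give 1-[(3R,4R)-3,4-epoxy-5-methoxy-2,2-dimethyl-3,4-dihydro-2H-chromen-8-yl]ethan-1-one F4. Hydrogenolysis of the benzylic C4–O bond (H2, Pd/C, EtOAc) gives 1-[(3R)-3-hydroxy-5-methoxy-2,2-dimethyl-3,4-dihydro-2H-chromen-8-yl]ethan-1-one F5. Claisen–Schmidt condensation of F5 with 8 (KOH, EtOH; the aryl silyl ether is cleaved by hydroxide in the same flask) returns to 14.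

**Step 5.** C-methylation may compete with O-methylation of the ambident enolate, and the lactone may open under carbonate. The fallback sets out from 4 and comes back at 6, so the methyl group arrives on oxygen as part of an ortho ester. 4 is converted (LiN(i-Pr)2, TMSCl, THF, −78 °C) into tert-butyl{[(3R)-2,2-dimethyl-6-[(trimethylsilyl)oxy]-3,4-dihydro-2H-pyran-3-yl]oxy}dimethylsilane F6. F6 is condensed with trimethyl orthoacetate in a Mukaiyama-type reaction (ZnCl2 cat., CH2Cl2, −78 → 0 °C) to (5R)-5-{[tert-butyl(dimethyl)silyl]oxy}-3-(1,1-dimethoxyethyl)-6,6-dimethyloxan-2-one F7. Base-induced loss of methanol (DBU, PhMe, heat) gives 6.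

**Step 4.** O-acylation and self-condensation of the lactone enolate may compete with C-acylation. The fallback sets out from 4 and comes back at 5. Aldol addition of the lithium enolate of 4 to acetaldehyde (LiN(i-Pr)2, THF, −78 °C) gives (5R)-5-{[tert-butyl(dimethyl)silyl]oxy}-3-(1-hydroxyethyl)-6,6-dimethyloxan-2-one F8 as a diastereomer mixture. Dess–Martin oxidation (CH2Cl2, NaHCO3) gives 5.

**Step 8.** Conjugate addition of the liberated N,O-dimethylhydroxylamine to the ynone during quench, or oligomerization of the cross-conjugated enynone, may erode the product. The fallback sets out from 10 and comes back at 11. Reduction of 10 (i-Bu2AlH, THF, −78 °C) gives (2E)-3-(4-{[tert-butyl(dimethyl)silyl]oxy}phenyl)prop-2-enal F9. Addition of HC≡CMgBr gives racemic (1E)-1-(4-{[tert-butyl(dimethyl)silyl]oxy}phenyl)pent-1-en-4-yn-3-ol F10. Oxidation with MnO2 (CH2Cl2) gives 11 under neutral conditions with no amine present.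

**Step 1.** Enantioselection may be incomplete and the second carbonyl may be over-reduced to the diol. The fallback sets out from 1 and comes back at 2. Partial reduction (NaBH4, 0.3 equiv, MeOH, −20 °C) gives racemic 3-hydroxy-2,2-dimethylcyclopentan-1-one F11. Lipase-catalysed acylation (Pseudomonas cepacia lipase, vinyl acetate) should, by the empirical rule for secondary alcohols, acylate the R enantiomer to (1R)-2,2-dimethyl-3-oxocyclopentyl acetate F12, which is separated from the unreacted S alcohol. Mild methanolysis (K2CO3, MeOH, 0 °C) gives 2.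

## Further compounds

F1 | step 9 | 1-(2-hydroxy-4-methoxyphenyl)ethan-1-one (purchased) | CC(=O)c1ccc(OC)cc1O
F2 | step 9 | 1-{4-methoxy-2-[(2-methylbut-3-yn-2-yl)oxy]phenyl}ethan-1-one | CC(=O)c1ccc(OC)cc1OC(C)(C)C#C
F3 | step 9 | 1-(5-methoxy-2,2-dimethyl-2H-chromen-8-yl)ethan-1-one | CC(=O)c1ccc(OC)c2C=CC(C)(C)Oc12
F4 | step 9 | 1-[(3R,4R)-3,4-epoxy-5-methoxy-2,2-dimethyl-3,4-dihydro-2H-chromen-8-yl]ethan-1-one | CC(=O)c1ccc(OC)c2c1OC(C)(C)[C@@H]3O[C@H]23
F5 | step 9 | 1-[(3R)-3-hydroxy-5-methoxy-2,2-dimethyl-3,4-dihydro-2H-chromen-8-yl]ethan-1-one | CC(=O)c1ccc(OC)c2c1OC(C)(C)[C@H](O)C2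
F6 | step 5 | tert-butyl{[(3R)-2,2-dimethyl-6-[(trimethylsilyl)oxy]-3,4-dihydro-2H-pyran-3-yl]oxy}dimethylsilane | C[Si](C)(C)OC1=CC[C@@H](O[Si](C)(C)C(C)(C)C)C(C)(C)O1
F7 | step 5 | (5R)-5-{[tert-butyl(dimethyl)silyl]oxy}-3-(1,1-dimethoxyethyl)-6,6-dimethyloxan-2-one | COC(C)(OC)C1C[C@@H](O[Si](C)(C)C(C)(C)C)C(C)(C)OC1=O
F8 | step 4 | (5R)-5-{[tert-butyl(dimethyl)silyl]oxy}-3-(1-hydroxyethyl)-6,6-dimethyloxan-2-one (diastereomer mixture) | CC(O)C1C[C@@H](O[Si](C)(C)C(C)(C)C)C(C)(C)OC1=O
F9 | step 8 | (2E)-3-(4-{[tert-butyl(dimethyl)silyl]oxy}phenyl)prop-2-enal | O=C/C=C/c1ccc(O[Si](C)(C)C(C)(C)C)cc1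
F10 | step 8 | (1E)-1-(4-{[tert-butyl(dimethyl)silyl]oxy}phenyl)pent-1-en-4-yn-3-ol (racemic) | C#CC(O)/C=C/c1ccc(O[Si](C)(C)C(C)(C)C)cc1
F11 | step 1 | 3-hydroxy-2,2-dimethylcyclopentan-1-one (racemic) | O=C1CCC(O)C1(C)C
F12 | step 1 | (1R)-2,2-dimethyl-3-oxocyclopentyl acetate | CC(=O)O[C@@H]1CCC(=O)C1(C)C
A1 | alternative 1 | 1-[2-hydroxy-4-methoxy-3-(3-methylbut-2-en-1-yl)phenyl]ethan-1-one | CC(=O)c1ccc(OC)c(CC=C(C)C)c1O
A2 | alternative 1 | 1-(3-{[(2R)-3,3-dimethyloxiran-2-yl]methyl}-2-hydroxy-4-methoxyphenyl)ethan-1-one | CC(=O)c1ccc(OC)c(C[C@H]2OC2(C)C)c1O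
A3 | alternative 1 | 1-[(3R)-3-hydroxy-5-methoxy-2,2-dimethyl-3,4-dihydro-2H-chromen-8-yl]ethan-1-one | CC(=O)c1ccc(OC)c2c1OC(C)(C)[C@H](O)C2
A4 | alternative 2 | (3R)-3-{[tert-butyl(dimethyl)silyl]oxy}-6-methoxy-2-methylhex-5-yn-2-ol | COC#CC[C@@H](O[Si](C)(C)C(C)(C)C)C(C)(C)O
A5 | alternative 2 | 2-[(2R)-2-{[tert-butyl(dimethyl)silyl]oxy}-3-hydroxy-3-methylbutyl]-3-methoxyphenol | COc1cccc(O)c1C[C@@H](O[Si](C)(C)C(C)(C)C)C(C)(C)O
A6 | alternative 3 | 2,2-dimethyl-2,6,7,8-tetrahydro-5H-chromen-5-one | CC1(C)C=CC2=C(CCCC2=O)O1
A7 | alternative 3 | (3R)-8-acetyl-3-hydroxy-2,2-dimethyl-2,3,4,6,7,8-hexahydro-5H-chromen-5-one | CC(=O)C1CCC(=O)C2=C1OC(C)(C)[C@H](O)C2
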